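**Retrosynthetic overview**

1. The C6 2-(3,4-dimethoxyphenyl)ethyl chain is cut back to a C6 iodide and 3,4-dimethoxystyrene (Heck coupling, then a hydrogenation that also frees the catechol of ring B). The iodide comes from iodination ortho to the C7 hydroxyl.
2. The lactone is opened at O1–C8a. The route rests on this feature of ring A: C4a, which carries C4, is para to the C7 hydroxyl, and O1 sits on the neighbouring carbon C8a. A para-substituted phenol can therefore take the chain carboxylate at C4a by anodic dearomatization, and an acyloxy group can then be passed to C8a.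
3. In the five-membered spirolactone the lactone carbonyl oxygen points away from C8a and cannot bridge to it. The transfer is therefore relayed by acetic acid in the same operation: addition at C8a, loss of the spiro acyloxy group from C4a, then acyl exchange to the six-membered lactone.
4. The acid precursor, an (S)-3,3-diarylpropanoic acid, comes from rhodium-catalysed asymmetric conjugate addition of 3,4-bis(benzyloxy)phenylboronic acid to silyl-protected methyl 4-hydroxycinnamate. This sets the only stereocenter (C4 of the target).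
5. Ring order: rings A and B are bought; a transient spiro γ-lactone forms first, and the six-membered lactone is the only ring the route makes.

Key step: step 4

Assumption: the (1S,4S)-enantiomer of the diene ligand is taken to direct the aryl group to the Si face of C3 of 2; if an analytical run shows the opposite sense, the (1R,4R)-ligand is used and nothing else changes.

**Route**

Step 1
Reactants: 1 methyl (E)-3-(4-hydroxyphenyl)prop-2-enoate
Product: 2 methyl (E)-3-[4-(tert-butyldimethylsilyloxy)phenyl]prop-2-enoate
Conditions: TBSCl (1.2 equiv), imidazole (2.5 equiv), DMF, rt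
Reagents that add atoms: tert-butyldimethylsilyl chloride, CC(C)(C)[Si](C)(C)Cl
Why: Imidazole-promoted silyl ether formation masks the acidic phenol so that the enoate stays a neutral Michael acceptor in step 2; the ester and the E-alkene are inert.

Step 2
Reactants: 2 methyl (E)-3-[4-(tert-butyldimethylsilyloxy)phenyl]prop-2-enoate; 3 3,4-bis(benzyloxy)phenylboronic acid
Product: 4 methyl (S)-3-[3,4-bis(benzyloxy)phenyl]-3-[4-(tert-butyldimethylsilyloxy)phenyl]propanoate
Conditions: 3 (2 equiv), Rh(acac)(C2H4)2 (3 mol%), (1S,4S)-2,5-diphenylbicyclo[2.2.2]octa-2,5-diene (3.3 mol%), 1,4-dioxane/H2O (10:1), 60 °C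
Reagents that add atoms: none
Why: Hayashi–Miyaura reaction: the aryl group of 3 is transmetalated to monovalent rhodium bound to the C2-symmetric diene, the aryl–rhodium adds across C2=C3 of 2 from the Si face of C3 selected by the ligand, and water protonates the rhodium enolate, so the new stereocenter is set as S; benzyl and silyl ethers are inert under these near-neutral conditions.

Step 3
Reactants: 4 methyl (S)-3-[3,4-bis(benzyloxy)phenyl]-3-[4-(tert-butyldimethylsilyloxy)phenyl]propanoate
Product: 5 (S)-3-[3,4-bis(benzyloxy)phenyl]-3-(4-hydroxyphenyl)propanoic acid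
Conditions: LiOH·H2O (5 equiv), THF/MeOH/H2O (3:1:1), rt to 40 °C; then 1 M HCl
Reagents that add atoms: lithium hydroxide, [Li+].[OH-]
Why: Saponification of the methyl ester, with hydroxide also cleaving the aryl silyl ether at silicon, should free acid and phenol in one operation; the benzyl ethers are stable and the stereocenter carries neither an acidic hydrogen nor a leaving group.

Step 4
Reactants: 5 (S)-3-[3,4-bis(benzyloxy)phenyl]-3-(4-hydroxyphenyl)propanoic acid
Product: 8 (R)-4-[3,4-bis(benzyloxy)phenyl]-7-hydroxy-3,4-dihydrocoumarin, via spirolactone 6 (not isolated), via aryl acetate acid 7 (not isolated)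
Conditions: a) undivided cell, graphite anode, Pt cathode, Bu4NOAc (0.1 M), CH2Cl2/AcOH (9:1), constant current at the phenol wave, 2.1 F/mol, rt; b) BF3·OEt2 (excess), 0 °C to rt; c) concentrate, 3 M HCl, 1,4-dioxane, 60 °C, then PhMe azeotrope
Reagents that add atoms: acetic acid, CC(=O)O
Why: Proposed new method: acetate-assisted two-electron oxidation of the phenol of 5 at carbon, at a potential below that of the bis(benzyloxy)arene of ring B, gives a phenoxonium ion that the chain carboxylate traps at C4a in a 5-exo spirocyclization to 6, as in the known anodic and PhI(OAc)2 spirolactonizations of 3-(4-hydroxyphenyl)propanoic acids. The carbonyl oxygen of this five-membered lactone is held anti to C4a and cannot bridge to C8a, so the acyloxy shift is relayed by acetic acid: with BF3 on the dienone oxygen, acetic acid adds to C8a (C5 is equivalent after aromatization), the spiro C4a–O bond ionizes and H-8a is lost, which puts an acyloxy oxygen on C8a in 7 as the spiro acyloxy group leaves C4a. The closest known reaction types are the acid-promoted 1,2-acyloxy shift of open-chain para-quinol esters to resorcinol monoesters and the Thiele–Winter acetoxylation of quinones; neither has been run on a spirolactone dienone. Aqueous acid then exchanges the acetyl group for the chain acyl group: the acetate is hydrolysed and the C8a hydroxyl closes the six-membered lactone on the carboxyl group by 6-exo-trig acyl substitution, so O1–C8a and the lactone ring both come from this step. No stereocenter is formed, and C4 keeps its configuration because none of its bonds is broken (S in 5 becomes R in 6 to 8 only through the change of substituent priorities). The step needs oxygen delivery to C8a to outrun 1,2-shift of C4 (which would give the 6-hydroxy isomer) and oxidation of the phenol to outrun that of ring B; the first is served by the large excess of the carboxylic acid nucleophile and by the poor cation stabilization an acyloxy group offers to a C4 shift, the second by the acetate buffer.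

Step 5
Reactants: 8 (R)-4-[3,4-bis(benzyloxy)phenyl]-7-hydroxy-3,4-dihydrocoumarin
Product: 9 (R)-4-[3,4-bis(benzyloxy)phenyl]-7-hydroxy-6-iodo-3,4-dihydrocoumarin
Conditions: NIS (1.05 equiv), MeCN, 0 °C to rt, dark
Reagents that add atoms: N-iodosuccinimide, O=C1CCC(=O)N1I
Why: Electrophilic aromatic iodination ortho to the free C7 hydroxyl: C6 is ortho to the hydroxyl and para to the lactone oxygen and is less hindered than C8 between two oxygens, while the acid-free conditions should leave the less reactive ether ring B and the lactone untouched.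

Step 6
Reactants: 9 (R)-4-[3,4-bis(benzyloxy)phenyl]-7-hydroxy-6-iodo-3,4-dihydrocoumarin; 10 3,4-dimethoxystyrene
Product: 11 (R)-4-[3,4-bis(benzyloxy)phenyl]-6-[(E)-2-(3,4-dimethoxyphenyl)ethenyl]-7-hydroxy-3,4-dihydrocoumarin
Conditions: 10 (1.5 equiv), Pd(OAc)2 (5 mol%), Bu4NCl (1 equiv), NaHCO3 (2.5 equiv), DMF, 70 °C
Reagents that add atoms: none
Why: Mizoroki–Heck reaction: oxidative addition of the C6–I bond to zerovalent palladium, insertion at the terminal alkene carbon and syn β-hydride elimination should give the E-stilbene; hydrogencarbonate is too weak a base to open the lactone, and no stereocenter is involved.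

Step 7
Reactants: 11 (R)-4-[3,4-bis(benzyloxy)phenyl]-6-[(E)-2-(3,4-dimethoxyphenyl)ethenyl]-7-hydroxy-3,4-dihydrocoumarin
Product: 12 (R)-4-(3,4-dihydroxyphenyl)-6-[2-(3,4-dimethoxyphenyl)ethyl]-7-hydroxy-3,4-dihydrocoumarin
Conditions: H2 (1 atm), 10% Pd/C, EtOAc/THF, rt; filtration under argon
Reagents that add atoms: none
Why: Heterogeneous hydrogenation saturates the stilbene double bond and hydrogenolysis cleaves both benzyl ethers in the same operation; the aryl ester lactone and the C4 stereocenter, which has no benzylic heteroatom bond, are not affected.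

**Compound list**

1 | methyl (E)-3-(4-hydroxyphenyl)prop-2-enoate (methyl 4-hydroxycinnamate) | COC(=O)/C=C/c1ccc(O)cc1 | starting material
2 | methyl (E)-3-[4-(tert-butyldimethylsilyloxy)phenyl]prop-2-enoate | COC(=O)/C=C/c1ccc(O[Si](C)(C)C(C)(C)C)cc1 | intermediate
3 | 3,4-bis(benzyloxy)phenylboronic acid | OB(O)c1ccc(OCc2ccccc2)c(OCc2ccccc2)c1 | starting material
4 | methyl (S)-3-[3,4-bis(benzyloxy)phenyl]-3-[4-(tert-butyldimethylsilyloxy)phenyl]propanoate | COC(=O)C[C@@H](c1ccc(O[Si](C)(C)C(C)(C)C)cc1)c1ccc(OCc2ccccc2)c(OCc2ccccc2)c1 | intermediate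
5 | (S)-3-[3,4-bis(benzyloxy)phenyl]-3-(4-hydroxyphenyl)propanoic acid | OC(=O)C[C@@H](c1ccc(O)cc1)c1ccc(OCc2ccccc2)c(OCc2ccccc2)c1 | intermediate
6 | (4R)-4-[3,4-bis(benzyloxy)phenyl]-1-oxaspiro[4.5]deca-6,9-diene-2,8-dione | O=C1C[C@H](c2ccc(OCc3ccccc3)c(OCc3ccccc3)c2)C2(O1)C=CC(=O)C=C2 | intermediate
7 | (R)-3-[2-(acetyloxy)-4-hydroxyphenyl]-3-[3,4-bis(benzyloxy)phenyl]propanoic acid | OC(=O)C[C@@H](c1ccc(O)cc1OC(C)=O)c1ccc(OCc2ccccc2)c(OCc2ccccc2)c1 | intermediate
8 | (R)-4-[3,4-bis(benzyloxy)phenyl]-7-hydroxy-3,4-dihydrocoumarin | O=C1C[C@@H](c2ccc(O)cc2O1)c1ccc(OCc2ccccc2)c(OCc2ccccc2)c1 | intermediate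
9 | (R)-4-[3,4-bis(benzyloxy)phenyl]-7-hydroxy-6-iodo-3,4-dihydrocoumarin | O=C1C[C@@H](c2cc(I)c(O)cc2O1)c1ccc(OCc2ccccc2)c(OCc2ccccc2)c1 | intermediate
10 | 3,4-dimethoxystyrene | C=Cc1ccc(OC)c(OC)c1 | starting material
11 | (R)-4-[3,4-bis(benzyloxy)phenyl]-6-[(E)-2-(3,4-dimethoxyphenyl)ethenyl]-7-hydroxy-3,4-dihydrocoumarin | O=C1C[C@@H](c2cc(/C=C/c3ccc(OC)c(OC)c3)c(O)cc2O1)c1ccc(OCc2ccccc2)c(OCc2ccccc2)c1 | intermediate
12 | (R)-4-(3,4-dihydroxyphenyl)-6-[2-(3,4-dimethoxyphenyl)ethyl]-7-hydroxy-3,4-dihydrocoumarin (CNP0376539.1) | COc1ccc(CCc2cc3c(cc2O)OC(=O)C[C@@H]3c2ccc(O)c(O)c2)cc1OC | target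

**Step count**

Total steps: 7. Longest linear sequence: 7 steps (1 to 12).

**Steps most likely to fail**

Step 4 (proposed new method). What may go wrong: 1,2-shift of C4 in the Lewis-acid-activated spirodienone instead of acyloxy delivery to C8a, fragmentation of the C4–C4a bond, Friedel–Crafts attack of ring B on the activated dienone, or anodic over-oxidation of ring B. The fallback sets out from 3 and builds the lactone by the C4–aryl bond instead, using known chemistry. Commercial 7-hydroxycoumarin is silylated (TBSCl, imidazole, DMF) to 7-(tert-butyldimethylsilyloxy)coumarin F1. Boronic acid 3 is then added to F1 in a Hayashi–Miyaura reaction (Rh(acac)(C2H4)2, (R)-SEGPHOS, 1,4-dioxane/H2O, 60 °C), a known asymmetric arylation of coumarins; the SEGPHOS enantiomer is chosen, and confirmed as for step 2, to give (R)-4-[3,4-bis(benzyloxy)phenyl]-7-(tert-butyldimethylsilyloxy)chroman-2-one F2. HF·pyridine in THF removes the silyl group, and the route is rejoined at 8.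

Step 5. What may go wrong: attack of the iodinating agent at C8 or on the electron-rich ring B, or double iodination. The fallback sets out from 8 and introduces the C6 carbon by a reaction that acts only on the phenoxide ring and at its less hindered ortho position. Magnesium-mediated ortho-formylation (MgCl2, Et3N, paraformaldehyde, MeCN, reflux) should give (R)-4-[3,4-bis(benzyloxy)phenyl]-7-hydroxy-2-oxochroman-6-carbaldehyde F3. A Wittig reaction with commercial (3,4-dimethoxybenzyl)triphenylphosphonium bromide (K2CO3, 18-crown-6, CH2Cl2) should then give (R)-4-[3,4-bis(benzyloxy)phenyl]-6-[2-(3,4-dimethoxyphenyl)ethenyl]-7-hydroxychroman-2-one as an E/Z mixture F4, whose E isomer is 11. Hydrogenation of the mixture under the conditions of step 7 rejoins the route at 12.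

Step 6. What may go wrong: slow or unselective coupling of the free ortho-iodophenol under basic palladium conditions, with lactone opening, oxidative cyclization of the ortho-hydroxystilbene or polymerization of the electron-rich styrene. The fallback sets out from 9 and 10 and forms the saturated chain directly by an sp3–sp2 coupling. Hydroboration of 10 with 9-borabicyclo[3.3.1]nonane (9-BBN-H, THF) gives 9-[2-(3,4-dimethoxyphenyl)ethyl]-9-borabicyclo[3.3.1]nonane F5. B-alkyl Suzuki–Miyaura coupling of F5 with 9 (PdCl2(dppf), K3PO4, DMF/THF/H2O, 50 °C, acidic work-up to reclose any opened lactone) should give (R)-4-[3,4-bis(benzyloxy)phenyl]-6-[2-(3,4-dimethoxyphenyl)ethyl]-7-hydroxychroman-2-one F6. Hydrogenolysis of the benzyl ethers under the conditions of step 7 rejoins the route at 12.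

**Further compounds**

F1 | step 4 | 7-(tert-butyldimethylsilyloxy)coumarin | O=C1C=Cc2ccc(O[Si](C)(C)C(C)(C)C)cc2O1
F2 | step 4 | (R)-4-[3,4-bis(benzyloxy)phenyl]-7-(tert-butyldimethylsilyloxy)chroman-2-one | O=C1C[C@@H](c2ccc(O[Si](C)(C)C(C)(C)C)cc2O1)c1ccc(OCc2ccccc2)c(OCc2ccccc2)c1
F3 | step 5 | (R)-4-[3,4-bis(benzyloxy)phenyl]-7-hydroxy-2-oxochroman-6-carbaldehyde | O=C1C[C@@H](c2cc(C=O)c(O)cc2O1)c1ccc(OCc2ccccc2)c(OCc2ccccc2)c1
F4 | step 5 | (R)-4-[3,4-bis(benzyloxy)phenyl]-6-[2-(3,4-dimethoxyphenyl)ethenyl]-7-hydroxychroman-2-one (E/Z mixture) | O=C1C[C@@H](c2cc(C=Cc3ccc(OC)c(OC)c3)c(O)cc2O1)c1ccc(OCc2ccccc2)c(OCc2ccccc2)c1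
F5 | step 6 | 9-[2-(3,4-dimethoxyphenyl)ethyl]-9-borabicyclo[3.3.1]nonane | COc1ccc(CCB2C3CCCC2CCC3)cc1OC
F6 | step 6 | (R)-4-[3,4-bis(benzyloxy)phenyl]-6-[2-(3,4-dimethoxyphenyl)ethyl]-7-hydroxychroman-2-one | O=C1C[C@@H](c2cc(CCc3ccc(OC)c(OC)c3)c(O)cc2O1)c1ccc(OCc2ccccc2)c(OCc2ccccc2)c1
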